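A direct plan would assemble the open 1,3-diketone and close the pyranone at oxygen. Ortho-formylation of the parent phenol would give aldehyde A1, 2-hydroxy-3,4,5-trimethoxybenzaldehyde, and A1 would be masked as its methoxymethyl ether A2. A thiazolylidene-derived acyl anion of A2 would be alkylated by the bromoketone A3, 2-bromo-1-(3,4-dimethoxyphenyl)ethan-1-one, to the 1,3-diketone A4, and acid would unmask and cyclodehydrate A4 (O1–C2 closure).
Its weakest steps would be:
- the carbene-catalysed union of A2 with A3, which would lack close precedent for a doubly ortho-substituted aldehyde, and in which the bromoketone would alkylate the carbene and self-condense under the Cs2CO3 base;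
- the masking of A1 and the later unmasking of the phenol, which would add operations and a carcinogenic chloromethyl ether without adding complexity;
- the formylation to A1, which would serve only to reach the aldehyde oxidation level that the umpolung demands.

The route rests on the C4–C4a bond. Ring A of the target is a tetraoxygenated benzene whose single carbon substituent (C4 on C4a) lies next to the oxygen-bearing C8a and para to the C7 methoxy group, while the other neighbour of C8a (C8) is blocked by a methoxy group. O1–C2 is therefore made first, by conjugate addition of the free phenol to an arylpropiolate, and the pyranone is closed at carbon by Friedel–Crafts acylation of the resulting 3-aryl-3-aryloxyacrylic acid, which can give only the 6,7,8-pattern. The phenol needs no protection, the carbonyl carbon arrives at the acid oxidation level, and no carbene-catalysed coupling or formylation is required.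

Key step: step 3

Assumption: the enol ether of step 2 is drawn as its Z isomer; a Z/E mixture would serve equally, because the geometry equilibrates in the acid of step 3.

**Step 1**
Reactants: 1 4-ethynyl-1,2-dimethoxybenzene
Product: 3 methyl 3-(3,4-dimethoxyphenyl)prop-2-ynoate, via lithium acetylide 2 (not isolated)
Conditions: n-BuLi (1.05 equiv), THF, −78 °C, 30 min; added by cannula to ClCO2Me (1.5 equiv), THF, −78 to 0 °C; aq NH4Cl
Reagents that add atoms: methyl chloroformate, COC(=O)Cl
Why: Deprotonation of the terminal alkyne and C-acylation of the lithium acetylide with a chloroformate is a standard alkynoate synthesis, and inverse addition into excess chloroformate should suppress attack of a second acetylide on the product ester; no stereocentre is formed.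

**Step 2**
Reactants: 3 methyl 3-(3,4-dimethoxyphenyl)prop-2-ynoate; 4 2,3,4-trimethoxyphenol
Product: 6 (2Z)-3-(3,4-dimethoxyphenyl)-3-(2,3,4-trimethoxyphenoxy)prop-2-enoic acid, via methyl ester 5 (not isolated)
Conditions: 4 (1.15 equiv), Cs2CO3 (20 mol%), DMSO, 70 °C, argon; then LiOH (3 equiv), H2O, 40 °C; 1 M HCl to pH 3, 0 °C (6 separated from excess 4 through aq NaHCO3)
Reagents that add atoms: lithium hydroxide, [Li+].[OH-]
Why: Base-catalysed oxa-Michael addition of the phenoxide to the β-carbon of the alkynoate gives an allenolate that is protonated anti to the incoming oxygen, so that the Z enol ether 5 should predominate, and hydroxide should then saponify the methyl ester faster than it attacks the donor-substituted β-carbon; no stereocentre is formed.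

**Step 3**
Reactants: 6 (2Z)-3-(3,4-dimethoxyphenyl)-3-(2,3,4-trimethoxyphenoxy)prop-2-enoic acid
Product: 8 2-(3,4-dimethoxyphenyl)-6,7,8-trimethoxy-4H-chromen-4-one, via acylium ion 7 (not isolated)
Conditions: P2O5 (7.7 wt%) in MeSO3H (Eaton's reagent), 0.1 M, 25 to 50 °C, argon; poured onto ice
Reagents that add atoms: none
Why: The medium should turn the acid into its mixed anhydride and then into acylium ion 7, which is stabilised by the ether oxygen (ketene–oxocarbenium resonance) and attacks the free carbon ortho to the ether oxygen of the trimethoxyphenoxy ring; loss of a proton from the arenium ion gives the 4-pyranone. The reaction type is the intramolecular Friedel–Crafts acylation by which 3-aryloxyacrylic and 3-aryloxycinnamic acids are cyclised to chromones and flavones. Ring C is closed at the C4–C4a bond, formally a 6-exo-dig attack of the arene on the acylium carbon, and no stereocentre is formed. The site on ring A is fixed, because the other carbon ortho to the ether oxygen carries a methoxy group and the remaining free carbon (the later C5) cannot reach the acylium carbon. The step needs six-membered closure onto ring A in preference to five-membered closure onto the dimethoxyphenyl ring (an indenone from the E isomer); the Z geometry from step 2, the E/Z equilibration by reversible protonation at the α-carbon with the flavone as the sink, and the deactivation of the dimethoxyphenyl ring by conjugation with the cationic C2 should secure this. A Brønsted acid at or below 50 °C without a Lewis acid should leave the five aryl methyl ethers intact, and the target has no methoxy group peri to the carbonyl.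

**Compound list**
1 | 4-ethynyl-1,2-dimethoxybenzene | COc1ccc(C#C)cc1OC | starting material
2 | lithium (3,4-dimethoxyphenyl)acetylide | COc1ccc(C#C[Li])cc1OC | intermediate
3 | methyl 3-(3,4-dimethoxyphenyl)prop-2-ynoate | COC(=O)C#Cc1ccc(OC)c(OC)c1 | intermediate
4 | 2,3,4-trimethoxyphenol | COc1ccc(O)c(OC)c1OC | starting material
5 | methyl (2Z)-3-(3,4-dimethoxyphenyl)-3-(2,3,4-trimethoxyphenoxy)prop-2-enoate | COC(=O)/C=C(\Oc1ccc(OC)c(OC)c1OC)c1ccc(OC)c(OC)c1 | intermediate
6 | (2Z)-3-(3,4-dimethoxyphenyl)-3-(2,3,4-trimethoxyphenoxy)prop-2-enoic acid | OC(=O)/C=C(\Oc1ccc(OC)c(OC)c1OC)c1ccc(OC)c(OC)c1 | intermediate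
7 | (2Z)-3-(3,4-dimethoxyphenyl)-3-(2,3,4-trimethoxyphenoxy)prop-2-enoylium (acylium ion, methanesulfonate as counter-ion) | [O+]#C/C=C(\Oc1ccc(OC)c(OC)c1OC)c1ccc(OC)c(OC)c1 | intermediate
8 | 2-(3,4-dimethoxyphenyl)-6,7,8-trimethoxy-4H-chromen-4-one (CNP0388881.0) | COc1ccc(-c2cc(=O)c3cc(OC)c(OC)c(OC)c3o2)cc1OC | target

Total step count: 3. Longest linear sequence: 3 steps (1 → 3 → 6 → 8; phenol 4 enters in step 2).

**Steps most likely to fail**

Step 3 (key step). The intramolecular acylation may lose to intermolecular acylation or sulfonylation at the electron-rich free carbon of ring A, to closure onto the dimethoxyphenyl ring, or to acid cleavage of the enol ether followed by decarboxylation. The fallback gives up the Friedel–Crafts closure and sets out from phenol 4. Iodination of its phenoxide (I2, NaHCO3, THF/H2O, 0 °C) at the only free position ortho to the hydroxyl would give 6-iodo-2,3,4-trimethoxyphenol (F1). Carbonylative annulation of F1 with alkyne 1 (PdCl2(PPh3)2, CO, Et2NH, 120 °C) would then proceed by oxidative addition to zerovalent palladium, CO insertion, alkynylation, addition of diethylamine to the ynone and 6-endo closure of the enaminone, and would come back to the route at target 8.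

Step 2. The phenoxide may add too slowly to an alkyne whose β-carbon is deactivated by the electron-rich aryl group, or hydroxide may displace the aryloxy group during the saponification. The fallback sets out from alkynoate 3. Hydroiodination (NaI, AcOH, 110 °C, anti addition) would give methyl (2Z)-3-(3,4-dimethoxyphenyl)-3-iodoprop-2-enoate (F2). Ullmann-type C–O coupling of F2 with phenol 4 (CuI, N,N-dimethylglycine, Cs2CO3, dioxane, 90 °C, retention of geometry) would come back to the route at ester 5, which would be isolated and saponified under milder conditions (LiOH, THF/H2O, 0 °C) to 6.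

Step 1. The acetylide may add a second time to the newly formed ester, or the acylation may remain incomplete. The fallback sets out from alkyne 1. The acetylide would be trapped with carbon dioxide instead (n-BuLi, THF, −78 °C; CO2; HCl) to give 3-(3,4-dimethoxyphenyl)prop-2-ynoic acid (F3), whose carboxylate cannot take up a second acetylide. O-Methylation of F3 (MeI, K2CO3, DMF, 25 °C) would come back to the route at 3.

**Further compounds**
F1 | step 3 | 6-iodo-2,3,4-trimethoxyphenol | COc1cc(I)c(O)c(OC)c1OC
F2 | step 2 | methyl (2Z)-3-(3,4-dimethoxyphenyl)-3-iodoprop-2-enoate | COC(=O)/C=C(\I)c1ccc(OC)c(OC)c1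
F3 | step 1 | 3-(3,4-dimethoxyphenyl)prop-2-ynoic acid | OC(=O)C#Cc1ccc(OC)c(OC)c1
A1 | direct plan | 2-hydroxy-3,4,5-trimethoxybenzaldehyde | COc1cc(C=O)c(O)c(OC)c1OC
A2 | direct plan | 2-(methoxymethoxy)-3,4,5-trimethoxybenzaldehyde | COCOc1c(C=O)cc(OC)c(OC)c1OC
A3 | direct plan | 2-bromo-1-(3,4-dimethoxyphenyl)ethan-1-one | COc1ccc(C(=O)CBr)cc1OC
A4 | direct plan | 1-(3,4-dimethoxyphenyl)-3-[2-(methoxymethoxy)-3,4,5-trimethoxyphenyl]propane-1,3-dione | COCOc1c(OC)c(OC)c(OC)cc1C(=O)CC(=O)c1ccc(OC)c(OC)c1
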